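The data were generated by integration on assumed constants; scatter was added.

Chains are to be estimated from the plateaus, not guessed.

all flasks: impurity 2.5 mM
- blue: free monomer 19 mM; transfer agent 5.7 mM; pre-initiator 6.7 mol%; run made earlier
- ochre: free monomer 19 mM; transfer agent 5.7 mM; pre-initiator 15 mol%; run made earlier
- violet: free monomer 9.5 mM; transfer agent 5.7 mM; pre-initiator 10 mol%; run made earlier
- flask: free monomer 19 mM; transfer agent 5.70 mM; pre-initiator 10 mol%; time 25 h

| run | time / h | monomer in chains / % | free monomer / % |
|---|---|---|---|
| blue | 2.50 | 44.7 | 56.2 |
| blue | 8.00 | 67.2 | 32.0 |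
| blue | 12.0 | 71.3 | 28.2 |
| blue | 20.0 | 72.4 | 26.9 |
| ochre | 5.00 | 88.6 | 10.8 |
| ochre | 10.0 | 95.4 | 4.8 |
| ochre | 15.0 | 96.2 | 4.4 |
| ochre | 20.0 | 96.4 | 4.0 |
| violet | 5.00 | 38.9 | 60.9 |
| violet | 10.0 | 46.1 | 52.9 |
| violet | 15.0 | 48.6 | 51.8 |
| violet | 20.0 | 49.8 | 51.5 |

(scatter of a reading: 0.5 percentage points)

- the average divides the monomer in chains by the number of chains begun, living and dead together
- the analysis behind the earlier runs scatters by 0.5 percentage points, standard deviation
- the earlier runs do not show the number of chains; that part of a forecast is a guess

1. average number of monomer units in a chain (chains begun, living or dead) at 25 h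
2. part of the free monomer that has reacted at 25 h

**What does a plateau measure?** Blue and violet stall with free monomer left, at 26.9% and 51.5% of charge. I take the plateau log, ln(c(free monomer, start)/c(free monomer, end)), as proportional to chains begun, by a factor g that is equal in both runs, since their transfer agent is equal.

**What is the yield per pre-initiator?** Blue gives 1.03 /mM and violet, with half the free monomer, gives less, 0.699 /mM. Their ratio is 0.677.

**Your reading?** Suppose initiator is contested by free monomer and impurity. With free monomer far ahead, each initiator begins a chain; far behind, the chain share is proportional to c(free monomer). Joining both ends, share = c(free monomer)/(c(free monomer) + s·c(impurity)). The ratio then gives the selectivity factor s, initiator capture by impurity against chain starts, as 6.92.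

**And this flask?** Its share is 52.3%, so 0.994 mM chains. Blue sets g at 1.97 /mM, so I reckon c 85.9% and dp 16.4.

**But ochre yields 1.13 /mM, above blue. Is the share really fixed?** No. It holds impurity at its charge, and ochre suggests that more pre-initiator uses impurity up, so my share may read low for this flask.

The forecast says c 88%, interpolated from the plateau logs, and dp 3.4, from a separately guessed chain count, on the ground “Transfer probably dominates”. Its c stands near mine, but my dp is higher.

The flask gives dp 16.1 and c 87.6%.

    free monomer + initiator → living end + monomer in chains (k = 31.5 /M/min)
    free monomer + living end → monomer in chains + living end, rate k2*[living end]*[free monomer] (k = 8.00 /M/min)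
    living end + transfer agent → dead chain (kL = 0.785 /M/min)
    initiator + impurity → spent initiator A (k = 226 /M/min)
    2 initiator → spent initiator B (k = 5.21 /M/min)
    pre-initiator → initiator (k = 0.0713 /min)

At 25.0 h the flask holds 1.03 mM dead chain and 0.00368 mM living end, against the 0.994 mM of chains reckoned. The same flask with 10 mM impurity and unchanged transfer agent takes the same s and g: share 21.5%, 0.409 mM chains, c 55.4%, dp 25.7. Simulated, that neighbour holds 0.412 mM dead chain at 25.0 h, with c 54.5% and dp 25.1.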